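If a vessel fills through a single slow inlet, one time constant tells how full it is at any moment, so I look for that constant in this reaction.

the same everywhere: substrate 0.036 M
- epsilon: partner 0.25 equiv; temperature 24 °C; run made earlier
- gamma: partner 1.5 equiv; temperature 54 °C; run made earlier
- dusk: partner 1.70 equiv; temperature 55 °C; time 10 min
- spring: partner 2.20 equiv; temperature 25 °C; time 10 min
- midnight: partner 1.10 equiv; temperature 25 °C; time 10 min
- autumn: partner 0.360 equiv; temperature 10 °C; time 10 min
- summer: partner 0.360 equiv; temperature 65 °C; time 10 min

- epsilon (time / min: target / %, substrate / %): 0.417: 1, 85; 0.833: 0, 69; 1.33: 3, 54; 2.50: 0, 32; 5.00: 2, 10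
- gamma (time / s: target / %, substrate / %): 10.0: 2, 10; 20.0: 7, 2; 40.0: 12, 0; 60.0: 20, 0; 80.0: 28, 1

(readings scatter by 1.5 percentage points)

* all flasks from highest to lowest amount of target, in percent of the substrate charged, at 10 min (dusk / spring / midnight / autumn / summer)
* the same order at 80 min (dusk / spring / midnight / autumn / summer)
* the amount of target, in percent of the substrate charged of the flask you put first, at 10 min
* the amount of target, in percent of the substrate charged of the flask you put last, at 10 min



First, does the substrate wait for the partner? In the epsilon run it falls to 10% with 0.25 equiv of partner charged, while target reads 2%. So its loss does not wait for partner, and it passes into something unseen.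

Second, how do the two clocks compare? In the gamma run substrate reads 10% at 10.0 s, which reads as a time constant of 4.34 s. Target reads 28% at 80.0 s, when substrate reads 1%, so the rest of the material stands in an unseen pool.

I define the filling time as the time constant of target rising first-order from that pool towards the whole charge. Integrating that rate gives a target share of one minus exp(−t/τ), and the last gamma reading then gives 4.06 min. As read from these single readings, this is 56.1 times the substrate's time constant, so the filling clock is the one to follow.

Third, how far does the dusk flask get? Its temperature of 55 °C lies close to gamma's 54 °C, so I keep gamma's pace. I assume a pseudo-first-order pool whose filling time shortens in proportion to partner, and this stays an assumption of mine. That gives 3.58 min for dusk, and at 10 min my reckoning is 93.9%, provided nothing else draws on the pool.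

The forecast, which has target forming "apparently from intermediate plus partner", gives dusk > summer > spring > midnight > autumn at 10 min and dusk > spring > midnight > summer > autumn at 80 min, with 85% first and 0.6% last, so its top lies below my figure.

The flasks give dusk > summer > spring > midnight > autumn at 10 min and dusk > spring > midnight > summer > autumn at 80 min, with dusk at 64.8% and autumn at 0.0986%.

    open intermediate + second intermediate → target (k = 0.0190 M⁻¹ s⁻¹, Ea = 66.0 kJ mol⁻¹)
    partner → second intermediate (k = 0.00160 s⁻¹, Ea = 81.0 kJ mol⁻¹)
    2 open intermediate → homo product (k = 0.0190 M⁻¹ s⁻¹, Ea = 53.0 kJ mol⁻¹)
    substrate ⇌ dormant form (K = 1.30, k = 5.00 × 10⁻⁴ s⁻¹, Ea = 82.0 kJ mol⁻¹, ΔH = −7.00 kJ mol⁻¹)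
    substrate → open intermediate (k = 0.00830 s⁻¹, Ea = 92.0 kJ mol⁻¹)
    (constants at 25 °C)

My dusk reckoning stands 29 percentage points above the flask. The pool holds open intermediate, and it has a second exit: pairs of open intermediate join into homo product, which holds 34.8% of the substrate charged in dusk at 10.0 min. That step is the main reason why dusk stops short of the whole charge, and with it struck out dusk gives 97.9%. For a flask like dusk with 0.680 equiv of partner, the filling time scaled to that charge gives 67.3%, but that flask gives 40.3% at 10 min, with homo product at 54.0%.

The data are simulated on assumed constants; scatter was added.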